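## Retrosynthetic overview

1. Feature: ring A is a resorcinol. The oxygens on C5 and C7 flank the unsubstituted C6, and the prenylated C8 sits next to the fusion carbon C8a. The run C5–C6–C7–C8 therefore has the carbonyl/methylene alternation of an acetoacetyl chain, held at both ends (C4a, C8a) by the pyranone ring C.
2. Endgame: target ⇐ 4'-O-desilylation ⇐ 7-O-methylation of the 5,7-diol, whose 5-OH is tied to C4=O.
3. Key disconnection C5–C6: 5,7-dihydroxyflavone ⇐ 4-pyranone bearing CO2Me (C5) on C4a and CH(prenyl)C(O)CH3 (C8, C7, C6) on C8a.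
4. Keto ester ⇐ lateral C-acetylation (C7–C8) of the 2-(4-methylpent-3-enyl)pyranone ester ⇐ 6-endo-dig O-closure of the tricarbonyl made from an arylpropioloyl chloride and γ-prenylated methyl acetoacetate. The prenyl group is fixed on the future C8 before any ring exists.
5. Ring order: ring B is bought, ring C is closed in step 6, ring A in step 8.

Key step: step 8

Assumption: flavone locants (O1, C2–C4, C4a, C5–C8, C8a, primed for ring B) are used for the corresponding atoms of all intermediates; the one stereocentre met on the way (C8 of the keto ester) is racemic and vanishes on aromatisation, the target being achiral.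

## Route

Step 1
Reactants: 1 4-hydroxy-2-methoxybenzaldehyde
Product: 2 2-methoxy-4-(triisopropylsilyloxy)benzaldehyde
Conditions: i-Pr3SiCl (1.1 equiv), imidazole (2 equiv), DMF, 0 °C → rt
Reagents that add atoms: triisopropylsilyl chloride, CC(C)[Si](Cl)(C(C)C)C(C)C
Why: Imidazole-promoted O-silylation of a phenol; the bulky aryl silyl ether should withstand n-BuLi, amide bases and carbonate and can be removed at the end by fluoride without touching the prenyl group.

Step 2
Reactants: 2 2-methoxy-4-(triisopropylsilyloxy)benzaldehyde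
Product: 3 1-(2,2-dibromoethenyl)-2-methoxy-4-(triisopropylsilyloxy)benzene
Conditions: CBr4 (1.5 equiv), PPh3 (3 equiv), CH2Cl2, 0 °C
Reagents that add atoms: carbon tetrabromide, BrC(Br)(Br)Br
Why: Corey–Fuchs dibromoolefination, a Wittig-type reaction of Ph3P=CBr2 that is reliable on electron-rich benzaldehydes and leaves the ethers alone.

Step 3
Reactants: 3 1-(2,2-dibromoethenyl)-2-methoxy-4-(triisopropylsilyloxy)benzene
Product: 5 3-[2-methoxy-4-(triisopropylsilyloxy)phenyl]prop-2-ynoic acid, via lithium acetylide 4 (not isolated)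
Conditions: n-BuLi (2.1 equiv), THF, −78 °C; CO2 (dry gas), −78 °C → 0 °C; cold 1 M HCl
Reagents that add atoms: carbon dioxide, O=C=O
Why: Second stage of the Corey–Fuchs sequence (Br/Li exchange, loss of LiBr, metalation of the alkyne) followed by carboxylation of the acetylide, all faster at −78 °C than ring lithiation.

Step 4
Reactants: 6 methyl acetoacetate; 7 prenyl bromide (1-bromo-3-methylbut-2-ene)
Product: 9 methyl 7-methyl-3-oxooct-6-enoate, via acetoacetate dianion 8 (not isolated)
Conditions: NaH (1.1 equiv), THF, 0 °C; n-BuLi (1.05 equiv), 0 °C; 7 (1.0 equiv), 0 °C → rt; 1 M HCl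
Reagents that add atoms: none
Why: Weiler dianion alkylation, in which the more basic γ-terminus takes the allylic bromide by SN2, so the prenyl group is placed only on the carbon that becomes C8.

Step 5
Reactants: 5 3-[2-methoxy-4-(triisopropylsilyloxy)phenyl]prop-2-ynoic acid; 9 methyl 7-methyl-3-oxooct-6-enoate
Product: 11 methyl 2-{3-[2-methoxy-4-(triisopropylsilyloxy)phenyl]prop-2-ynoyl}-7-methyl-3-oxooct-6-enoate, via arylpropioloyl chloride 10 (not isolated)
Conditions: 5, 1-chloro-N,N,2-trimethylprop-1-en-1-amine (1.05 equiv), CH2Cl2, 0 °C; then added to 9, MgCl2 (1.0 equiv), pyridine (2.0 equiv), CH2Cl2, 0 °C → rt; cold 1 M HCl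
Reagents that add atoms: 1-chloro-N,N,2-trimethylprop-1-en-1-amine, CC(C)=C(Cl)N(C)C (supplies only the chlorine of 10; none of its atoms stays in 11)
Why: Neutral chloroenamine activation avoids HCl addition to the electron-rich alkyne, and the chelated magnesium enolate of a β-keto ester is acylated on carbon by acid chlorides (MgCl2/pyridine soft-enolisation C-acylation), 1,2-attack on the acyl chloride being faster than conjugate addition.

Step 6
Reactants: 11 methyl 2-{3-[2-methoxy-4-(triisopropylsilyloxy)phenyl]prop-2-ynoyl}-7-methyl-3-oxooct-6-enoate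
Product: 12 methyl 6-[2-methoxy-4-(triisopropylsilyloxy)phenyl]-2-(4-methylpent-3-enyl)-4-oxo-4H-pyran-3-carboxylate
Conditions: Et3N (1.0 equiv), DMAP (0.2 equiv), MeCN, rt → 45 °C
Reagents that add atoms: none
Why: Intramolecular oxa-Michael addition of the enolised ketone oxygen to the aryl-bearing alkyne carbon (6-endo-dig, the polarity-matched mode, helped by reversible conjugate addition of DMAP) is the long-known way from acetylenic acyl β-keto esters to 4-pyranone-3-carboxylates, and the amine medium spares silyl ether, ester and alkene.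

Step 7
Reactants: 12 methyl 6-[2-methoxy-4-(triisopropylsilyloxy)phenyl]-2-(4-methylpent-3-enyl)-4-oxo-4H-pyran-3-carboxylate; 13 1-acetyl-1H-benzotriazole
Product: 15 methyl 6-[2-methoxy-4-(triisopropylsilyloxy)phenyl]-2-(6-methyl-2-oxohept-5-en-3-yl)-4-oxo-4H-pyran-3-carboxylate (racemic), via lateral lithium dienolate 14 (not isolated)
Conditions: LiN(SiMe3)2 (2.2 equiv), THF, −78 °C; 13 (1.2 equiv), −78 → −40 °C; AcOH, −78 °C
Reagents that add atoms: none
Why: The CH2 on C8a is vinylogously acidified by C4=O and the ester, and lateral Claisen-type C-acylation of 2-alkyl-4-pyranone anions is known; an N-acylbenzotriazole is preferred to a Weinreb amide because 14 is a stabilised, weak nucleophile, because any O-acetyl product is returned by benzotriazolide, and because the second equivalent of base stores 15 as its inert enolate until the cold acidic quench (C8 forms racemic and is erased in step 8).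

Step 8
Reactants: 15 methyl 6-[2-methoxy-4-(triisopropylsilyloxy)phenyl]-2-(6-methyl-2-oxohept-5-en-3-yl)-4-oxo-4H-pyran-3-carboxylate
Product: 18 5,7-dihydroxy-2-[2-methoxy-4-(triisopropylsilyloxy)phenyl]-8-(3-methylbut-2-enyl)chromen-4-one, via dilithium dianion 16 (not isolated), via ring-closed keto enolate 17 (not isolated)
Conditions: LiN(i-Pr)2 (commercial solution, 2.8 equiv), THF, −78 °C, then 0 °C; 1 M HCl
Reagents that add atoms: none
Why: The first equivalent of base removes the C8–H methine proton and the second a C6–H of the methyl ketone, a β-dicarbonyl-dianion type of deprotonation for which LiN(i-Pr)2 is used because LiN(SiMe3)2 is too weak; the unstabilised C6 terminus of 16 adds to the ester carbonyl C5, methoxide leaves, and 17 gives up a C6 proton to that methoxide to form the aromatic 5,7-bisphenoxide, protonated on work-up. The closest known reactions are the Claisen (Dieckmann-type) cyclisations of 3,5-dioxoalkanoate chains to resorcinols and of 2-(2-oxopropyl)benzoates to naphthalene-1,3-diols, the C8a=C4a bond of the pyranone taking the place of the arene bond. Ring A closes in a 6-(enolendo)-exo-trig mode (C6=C7 of the enolate inside the new ring, the ester C=O outside it), which is favoured for six-membered rings. No stereocentre is created and the racemic C8 centre of 15 disappears. The selectivity needed is C- over O-acylation, since the C7 enolate oxygen also reaches C5 through a six-membered transition state and would give the fused enol lactone; it is secured by the far higher nucleophilicity of the carbon terminus of the dianion and by the fact that lactone formation is reversed by LiOMe whereas aromatisation is not. The acetyl group has to lie on the C4a side of the C8–C8a bond, and rotation about this partial double bond on warming should feed the reactive rotamer.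

Step 9
Reactants: 18 5,7-dihydroxy-2-[2-methoxy-4-(triisopropylsilyloxy)phenyl]-8-(3-methylbut-2-enyl)chromen-4-one
Product: 19 5-hydroxy-7-methoxy-2-[2-methoxy-4-(triisopropylsilyloxy)phenyl]-8-(3-methylbut-2-enyl)chromen-4-one
Conditions: MeI (1.1 equiv), K2CO3 (1.1 equiv), acetone, rt
Reagents that add atoms: iodomethane, CI
Why: Williamson O-methylation under weak base, the classical selective 7-O-alkylation of 5,7-dihydroxyflavones: only the vinylogously acidic 7-OH is ionised, the 5-OH is held in a hydrogen bond to C4=O and the 4'-oxygen is silylated.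

Step 10
Reactants: 19 5-hydroxy-7-methoxy-2-[2-methoxy-4-(triisopropylsilyloxy)phenyl]-8-(3-methylbut-2-enyl)chromen-4-one
Product: 20 5-hydroxy-2-(4-hydroxy-2-methoxyphenyl)-7-methoxy-8-(3-methylbut-2-enyl)chromen-4-one
Conditions: Bu4NF (1.1 equiv), AcOH (1.1 equiv), THF, 0 °C
Reagents that add atoms: none
Why: Fluoride-induced cleavage of the aryl silyl ether, buffered with acetic acid so that the medium stays near neutral and the methyl ethers, prenyl group and pyranone are not affected.

## Compound list

1 | 4-hydroxy-2-methoxybenzaldehyde | COc1cc(O)ccc1C=O | starting material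
2 | 2-methoxy-4-(triisopropylsilyloxy)benzaldehyde | COc1cc(O[Si](C(C)C)(C(C)C)C(C)C)ccc1C=O | intermediate
3 | 1-(2,2-dibromoethenyl)-2-methoxy-4-(triisopropylsilyloxy)benzene | COc1cc(O[Si](C(C)C)(C(C)C)C(C)C)ccc1C=C(Br)Br | intermediate
4 | lithium [2-methoxy-4-(triisopropylsilyloxy)phenyl]acetylide (not isolated) | [Li+].[C-]#Cc1ccc(O[Si](C(C)C)(C(C)C)C(C)C)cc1OC | intermediate
5 | 3-[2-methoxy-4-(triisopropylsilyloxy)phenyl]prop-2-ynoic acid | OC(=O)C#Cc1ccc(O[Si](C(C)C)(C(C)C)C(C)C)cc1OC | intermediate
6 | methyl acetoacetate | COC(=O)CC(C)=O | starting material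
7 | prenyl bromide | CC(C)=CCBr | starting material
8 | sodium lithium dianion of methyl acetoacetate (not isolated) | [Na+].[Li+].C=C([O-])C=C([O-])OC | intermediate
9 | methyl 7-methyl-3-oxooct-6-enoate | COC(=O)CC(=O)CCC=C(C)C | intermediate
10 | 3-[2-methoxy-4-(triisopropylsilyloxy)phenyl]prop-2-ynoyl chloride (not isolated) | ClC(=O)C#Cc1ccc(O[Si](C(C)C)(C(C)C)C(C)C)cc1OC | intermediate
11 | methyl 2-{3-[2-methoxy-4-(triisopropylsilyloxy)phenyl]prop-2-ynoyl}-7-methyl-3-oxooct-6-enoate (drawn as triketo form; enolised, C2 labile) | COC(=O)C(C(=O)CCC=C(C)C)C(=O)C#Cc1ccc(O[Si](C(C)C)(C(C)C)C(C)C)cc1OC | intermediate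
12 | methyl 6-[2-methoxy-4-(triisopropylsilyloxy)phenyl]-2-(4-methylpent-3-enyl)-4-oxo-4H-pyran-3-carboxylate | COC(=O)c1c(CCC=C(C)C)oc(-c2ccc(O[Si](C(C)C)(C(C)C)C(C)C)cc2OC)cc1=O | intermediate
13 | 1-acetyl-1H-benzotriazole | CC(=O)n1nnc2ccccc21 | starting material
14 | lithium dienolate of 12, a 2-alkylidene-2H-pyran-4-olate (not isolated) | [Li+].COC(=O)C1=C([O-])C=C(c2ccc(O[Si](C(C)C)(C(C)C)C(C)C)cc2OC)OC1=CCC=C(C)C | intermediate
15 | methyl 6-[2-methoxy-4-(triisopropylsilyloxy)phenyl]-2-(6-methyl-2-oxohept-5-en-3-yl)-4-oxo-4H-pyran-3-carboxylate (racemic) | COC(=O)c1c(C(CC=C(C)C)C(C)=O)oc(-c2ccc(O[Si](C(C)C)(C(C)C)C(C)C)cc2OC)cc1=O | intermediate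
16 | dilithium dianion of 15 (not isolated) | [Li+].[Li+].C=C([O-])C(CC=C(C)C)=C1OC(c2ccc(O[Si](C(C)C)(C(C)C)C(C)C)cc2OC)=CC([O-])=C1C(=O)OC | intermediate
17 | lithium 7-enolate of the 2-aryl-8-prenyl-6H-chromene-4,5,7-trione (not isolated) | [Li+].O=C1CC([O-])=C(CC=C(C)C)c2oc(-c3ccc(O[Si](C(C)C)(C(C)C)C(C)C)cc3OC)cc(=O)c21 | intermediate
18 | 5,7-dihydroxy-2-[2-methoxy-4-(triisopropylsilyloxy)phenyl]-8-(3-methylbut-2-enyl)chromen-4-one | CC(C)=CCc1c(O)cc(O)c2c(=O)cc(-c3ccc(O[Si](C(C)C)(C(C)C)C(C)C)cc3OC)oc12 | intermediate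
19 | 5-hydroxy-7-methoxy-2-[2-methoxy-4-(triisopropylsilyloxy)phenyl]-8-(3-methylbut-2-enyl)chromen-4-one | COc1cc(O)c2c(=O)cc(-c3ccc(O[Si](C(C)C)(C(C)C)C(C)C)cc3OC)oc2c1CC=C(C)C | intermediate
20 | 5-hydroxy-2-(4-hydroxy-2-methoxyphenyl)-7-methoxy-8-(3-methylbut-2-enyl)chromen-4-one | COc1cc(O)ccc1-c1cc(=O)c2c(O)cc(OC)c(CC=C(C)C)c2o1 | target

## Step count and risks

Total: 10 steps. Longest linear sequence: 9 steps (1 → 20 through steps 1, 2, 3, 5, 6, 7, 8, 9, 10). Step 4 is a one-step side branch.

Steps most likely to fail: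

**1. Step 8 (key step).**
- Risk: closure may go through the C7 enolate oxygen instead of C6. The second deprotonation may be incomplete. The liberated methoxide may attack the pyranone ring or the silyl ether.
- Fallback (from 15, back at 19): the C7 carbonyl is masked as a methyl ether before ring closure. This removes the oxygen nucleophile and the need for a dianion, and it installs the 7-O-methyl group.
- HC(OMe)3 and cat. p-TsOH in MeOH should give the dimethyl ketal F1.
- With LiN(i-Pr)2 (2.3 equiv, THF, −78 → 0 °C) the C8 anion expels methoxide (E1cB) to give the methyl enol ether F2 in the flask.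
- A second deprotonation takes a C6 proton, now vinylogously acidified through C7=C8–C8a=C4a.
- The resulting trienolate closes on the ester. This is a vinylogous Dieckmann condensation, which can equally be read as an anionic 6π-electrocyclisation of C6=C7–C8=C8a–C4a=C5.
- Loss of methoxide and aromatisation lead directly to 19, so step 9 is not needed.

**2. Step 7.**
- Risk: the acyl group may transfer to oxygen rather than to the hindered, ester-stabilised lateral carbon. Proton exchange may also stall the conversion.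
- Fallback (from 6 and 7, using 10 from step 5, back at 15): C6 and C7 are brought in as a masked acetyl group before ring C exists.
- K2CO3 in acetone should give methyl 2-acetyl-5-methylhex-4-enoate F3.
- Ethylene glycol with cat. p-TsOH (Dean–Stark) gives the dioxolane ester F4.
- KOH in aqueous MeOH, with careful acidification, gives the dioxolane acid F5.
- Carbonyldiimidazole gives the acyl imidazole F6, which Mg(O2CCH2CO2Me)2 homologates (Masamune–Brooks) to the β-keto ester F7.
- F7 is acylated with 10 as in step 5 to the tricarbonyl compound F8, which is closed as in step 6 to the pyranone dioxolane F9.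
- Pyridinium p-toluenesulfonate in wet acetone then releases the ketone 15.

**3. Step 6.**
- Risk: the ring may close in the wrong mode (5-exo attack, or attack by the ester oxygen). The amine may also deacylate the tricarbonyl compound.
- Fallback (from 2 and 9, back at 12): ring C is built from an aroylketene instead of an ynone.
- Pinnick oxidation of 2 (NaClO2, NaH2PO4, 2-methylbut-2-ene, t-BuOH/H2O) should give 2-methoxy-4-(triisopropylsilyloxy)benzoic acid F10.
- EDC/DMAP coupling with Meldrum's acid gives the aroyl Meldrum's acid F11.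
- 9 and pyrrolidine (toluene, Dean–Stark) give the pyrrolidine enamino ester F12.
- Heating F11 with F12 in toluene at 110 °C releases the aroylketene F13. Its ketene carbon is attacked by the enamine α-carbon, and the aroyl oxygen closes on the iminium carbon.
- Loss of pyrrolidine gives 12, and steps 2, 3, 5 and 6 are then bypassed.

Further compounds

F1 | step 8 | methyl 2-(2,2-dimethoxy-6-methylhept-5-en-3-yl)-6-[2-methoxy-4-(triisopropylsilyloxy)phenyl]-4-oxo-4H-pyran-3-carboxylate (racemic) | COC(=O)c1c(C(CC=C(C)C)C(C)(OC)OC)oc(-c2ccc(O[Si](C(C)C)(C(C)C)C(C)C)cc2OC)cc1=O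
F2 | step 8 | methyl 2-(2-methoxy-6-methylhepta-2,5-dien-3-yl)-6-[2-methoxy-4-(triisopropylsilyloxy)phenyl]-4-oxo-4H-pyran-3-carboxylate (C7=C8 geometry not fixed) | COC(=O)c1c(C(CC=C(C)C)=C(C)OC)oc(-c2ccc(O[Si](C(C)C)(C(C)C)C(C)C)cc2OC)cc1=O
F3 | step 7 | methyl 2-acetyl-5-methylhex-4-enoate (racemic) | COC(=O)C(CC=C(C)C)C(C)=O
F4 | step 7 | methyl 5-methyl-2-(2-methyl-1,3-dioxolan-2-yl)hex-4-enoate (racemic) | COC(=O)C(CC=C(C)C)C1(C)OCCO1
F5 | step 7 | 5-methyl-2-(2-methyl-1,3-dioxolan-2-yl)hex-4-enoic acid (racemic) | OC(=O)C(CC=C(C)C)C1(C)OCCO1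
F6 | step 7 | 1-(imidazol-1-yl)-5-methyl-2-(2-methyl-1,3-dioxolan-2-yl)hex-4-en-1-one (racemic) | O=C(C(CC=C(C)C)C1(C)OCCO1)n1ccnc1
F7 | step 7 | methyl 7-methyl-4-(2-methyl-1,3-dioxolan-2-yl)-3-oxooct-6-enoate (racemic) | COC(=O)CC(=O)C(CC=C(C)C)C1(C)OCCO1
F8 | step 7 | methyl 2-{3-[2-methoxy-4-(triisopropylsilyloxy)phenyl]prop-2-ynoyl}-7-methyl-4-(2-methyl-1,3-dioxolan-2-yl)-3-oxooct-6-enoate (racemic, enolised) | COC(=O)C(C(=O)C#Cc1ccc(O[Si](C(C)C)(C(C)C)C(C)C)cc1OC)C(=O)C(CC=C(C)C)C1(C)OCCO1
F9 | step 7 | methyl 6-[2-methoxy-4-(triisopropylsilyloxy)phenyl]-2-[4-methyl-1-(2-methyl-1,3-dioxolan-2-yl)pent-3-enyl]-4-oxo-4H-pyran-3-carboxylate (racemic) | COC(=O)c1c(C(CC=C(C)C)C2(C)OCCO2)oc(-c2ccc(O[Si](C(C)C)(C(C)C)C(C)C)cc2OC)cc1=O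
F10 | step 6 | 2-methoxy-4-(triisopropylsilyloxy)benzoic acid | COc1cc(O[Si](C(C)C)(C(C)C)C(C)C)ccc1C(=O)O
F11 | step 6 | 5-{hydroxy[2-methoxy-4-(triisopropylsilyloxy)phenyl]methylidene}-2,2-dimethyl-1,3-dioxane-4,6-dione | CC1(C)OC(=O)C(=C(O)c2ccc(O[Si](C(C)C)(C(C)C)C(C)C)cc2OC)C(=O)O1
F12 | step 6 | methyl (E)-7-methyl-3-(pyrrolidin-1-yl)octa-2,6-dienoate | COC(=O)/C=C(\CCC=C(C)C)N1CCCC1
F13 | step 6 | 3-[2-methoxy-4-(triisopropylsilyloxy)phenyl]-3-oxoprop-1-en-1-one (aroylketene) | O=C=CC(=O)c1ccc(O[Si](C(C)C)(C(C)C)C(C)C)cc1OC
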